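## Analysis of the target

The target 29 is a 7-hydroxycoumarin (benzene ring A, C4a to C8a; lactone ring B, O1 to C4) in which every carbon of ring A is substituted. C5 carries a 3-hydroxybutan-2-yl chain (benzylic carbon C1'', carbinol carbon C2''), C6 and C8 carry methyl groups and C7 the phenol. C3 bears a 2-methyl-2,3-dihydro-4H-pyran-4-on-6-yl ring (ring C, O1' to C6').

There are three stereocentres. C2' (R) in ring C is isolated from the others. C1'' (R) and C2'' (S) are contiguous and anti: with the chain drawn from C5 through C1'' and C2'' to the terminal methyl group, the methyl on C1'' and the hydroxyl on C2'' lie on opposite sides.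

Ring C is a β-alkoxy ketone and a vinylogous ester. Base can open it by β-elimination of O1' from C2', with loss of configuration, and amines or aqueous acid can add at C6'. The coumarin C4 is a Michael acceptor, and ring A is an oxidisable resorcinol. Before ring B exists, the C2'' hydroxyl sits γ to the formyl carbon that becomes C4 and would close a six-membered lactol.

The synthesis is hard for three reasons. The carbon chain on C5 is meta to both ring oxygens, so electrophilic substitution cannot place it. The stereodiad is acyclic, benzylic and far from any other control element. The union with ring C must not disturb C2'.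

The strategy rests on the C5 side chain. C2'' and its methyl group map onto C2 and C3 of (S)-lactic acid, and C1'' onto the lactate carboxyl carbon. An aryl ketone from lactate can therefore be methylenated to the allylic alcohol 12, whose free hydroxyl can hold a cationic rhodium catalyst on one alkene face and so set C1'' anti to C2''.

## Retrosynthetic reasoning

**29 from 28.** The last operation only frees the C2'' hydroxyl from its silyl ether. The oxygen must stay masked from the moment a formyl group stands next to the side chain (18) until ring B has consumed that aldehyde, because the free carbinol would trap the aldehyde as a lactol. The forward step has to cleave a hindered secondary silyl ether without base, since ring C does not tolerate it.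

**28 from 18 and 26.** The C3=C4 double bond and the O1–C2 lactone bond are cut together. This is the most convergent cut: ring B is formed in the same operation that joins the aromatic half to the complete ring C, and neither new bond is stereogenic. Ring C is brought in already closed (26). In the open diketo ester 24 the methylene between the two ketones is the more acidic one and would condense first. In 26 that carbon is part of a vinylogous ester, and the only acidic methylene left is the one next to the ester. The forward reaction must condense this methylene with a doubly ortho-substituted aldehyde and let the C8a phenol close the lactone under conditions mild enough for C2'.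

**26 from 24, from 21 and 22, from 19.** Ring C is opened at O1'–C6' (hemiketal formation and dehydration of the hydroxy diketo ester 25) and the chain is cut at C4'–C5'. The cut falls at a ketone, so the forward step is an acylation of dianion 23 by amide 21. The stereocentre is bought with hydroxy ester 19 and is never α to a carbonyl group that is being formed.

**18 from 16, from 14, from 13.** The C4–C4a bond is cut. C4a is the only unsubstituted ring carbon, ortho to one phenol and para to the other, so a phenoxide-directed one-carbon electrophile can only go there. The protecting-group order is set by two facts. Nucleophilic ether cleavage (thiolate) stops after the first phenoxide is formed, so both methyl ethers of a resorcinol cannot be removed that way. A boron halide removes both, but it would also remove a silyl ether and would cyclise a hydroxy aldehyde. The methyl ethers are therefore cleaved directly after the hydrogenation (13 to 14), when neither a silyl ether nor an aldehyde is present. All three hydroxyls are then silylated (15) and the two aryl silyl ethers are released again (16).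

**13 from 12.** Only two C–H bonds are formed, and with them the C1'' stereocentre. The cut is placed here because the free allylic hydroxyl of 12 is the one functional group close enough to direct a metal to one alkene face. The alkene is 1,1-disubstituted, so it is easy to make without any E/Z problem and carries an unhindered CH2 terminus.

**12 from 11, from 10, from 5 and 8.** The =CH2 carbon is removed (carbonyl methylenation of ketone 10) and the aryl–carbonyl bond is cut (addition of Grignard reagent 9 to the lactate amide 8). The silyl ether on the lactate oxygen is needed for the organomagnesium and methylenation steps and is taken off before the hydrogenation. Amide 8 comes from lactate 6 through ester 7.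

**5 from 3, from 2, from 1.** The bromine of 5 is meta to both methoxy groups, which excludes electrophilic bromination. A sterically controlled C–H borylation of the symmetric arene 1 places boron at exactly that carbon (2), and ipso substitution gives bromide 3. The bromine then serves twice. It acidifies the neighbouring ring hydrogen so that the second methyl group can be introduced through aryllithium 4, and it later becomes the Grignard carbon.

## Alternatives that were turned down

**Alternative 1:** Ring A would be built instead of bought. The C4a–C5 bond is cut, so ring A unfolds to an open-chain polycarbonyl compound capped as a dioxinone, with the silylated stereodiad attached to the C5 ketone. In the forward key step an amine base and then acid trigger aldol attack of C4a on the C5 carbonyl and dehydration to the aromatic benzodioxinone A1.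
- For it: all six substituents of ring A and the C4 carbon arrive in one step, and the meta relation between the chain and the oxygens costs nothing. On this point it is stronger than the chosen route, which needs borylation, bromination and a later ether cleavage.
- Against it: C1'' would be the α-carbon of a ketone that also carries a β-silyloxy group, inside a 1,3,5-tricarbonyl array. Under the basic aromatisation it can epimerise through the enol or lose silanolate by β-elimination.
- The anti diad would have to be made beforehand by a separate stereoselective reaction, and the two C-methyl groups would have to be placed on the chain regioselectively.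
- A1 holds C4 at the carboxyl oxidation level, so two redox steps are needed before the coumarin can be closed.
- Comparison: the chosen strategy creates C1'' on a finished arene and never places the diad next to an enolisable carbonyl. It offers a stereocentre that cannot be lost once made, in place of the shorter ring-A construction.

**Alternative 2:** Ring C would be made last. It is disconnected at C5'–C6' and at the ring oxygen, which leads to nitrile oxide A4 on C3 of the finished, doubly silylated coumarin and the alkyne (R)-pent-4-yn-2-ol A3. The forward key step is a [3+2] cycloaddition to the 3,5-disubstituted isoxazole A2. Reductive N–O cleavage and acid-induced replacement of the amino group by the C2' hydroxyl would then close ring C.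
- For it: the regiochemistry of a terminal alkyne with a nitrile oxide is dependable. C2' is carried as a plain secondary alcohol that cannot epimerise, and no amine catalyst ever meets the finished ring C. On this point it is stronger than the condensation chosen here.
- Against it: the coumarin must first be made with a C3 carbon handle and taken through oxime and hydroximoyl halide. The halogenation competes with substitution on the electron-rich ring A, the dipole dimerises, and the N–O reduction must spare the C3=C4 bond and the lactone.
- It also leaves the side-chain diad unsolved, so the chemistry of the chosen route up to the salicylaldehyde would be needed anyway.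
- Comparison: the chosen route unites two fragments of similar size in one operation that also closes ring B. The risk to C2' is met by a buffered catalyst and by a fallback that closes ring C last.

**Alternative 3:** The lactone bond O1–C8a would be formed by C–H functionalisation. The precursor is the (E)-acrylic acid A6, which has hydrogen at C8a. In the forward key step a flavin photocatalyst under blue light and air isomerises the alkene and closes the carboxylate oxidatively onto C8a, giving the protected target A5.
- For it: ring A needs no oxygen at C8a, which saves one phenol protecting group, and the conditions are neutral. On protecting-group economy at that position it is stronger.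
- Against it: A6 must itself be made by condensing an aryl aldehyde with the ring-C acetic acid unit, so the difficult C3–C4 bond formation is not avoided.
- A6 contains the enone of ring C as a second chromophore, an electron-rich arene and a tertiary benzylic C–H at C1'', all of which invite competing photochemistry and oxidation.
- The closure must occur at C8a next to the C8 methyl group and not at the substituted C5. The known umbelliferone-type cases are α-unsubstituted cinnamic acids.
- Comparison: in the chosen route both ring oxygens come with the symmetric starting arene 1, so the lactone closes by a thermal acyl transfer. What Alternative 3 saves in protection it pays for with an unproven photochemical step on the most advanced intermediate.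

Key step: step 9

Remark on the chemistry: LiN(i-Pr)2, Cp2TiMe2, HF·pyridine and both metal catalysts are taken as commercial reagents; bromide 3 is also an article of commerce, and steps 1 and 2 only make the route independent of that supply.

## Route

**Step 1**
Reactants: 1 2,6-dimethoxytoluene
Product: 2 2-(3,5-dimethoxy-4-methylphenyl)-4,4,5,5-tetramethyl-1,3,2-dioxaborolane
Conditions: B2pin2, [Ir(cod)(OMe)]2 (cod = 1,5-cyclooctadiene), 4,4'-di-tert-butyl-2,2'-bipyridine, THF, 80 °C
Reagents that add atoms: bis(pinacolato)diboron, CC1(C)OB(OC1(C)C)B1OC(C)(C)C(C)(C)O1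
Why: Iridium-catalysed C–H borylation is governed by steric access; in 1 only the hydrogen para to the methyl group has no ortho substituent, so boron goes meta to both methoxy groups, the position electrophilic substitution cannot reach.

**Step 2**
Reactants: 2 2-(3,5-dimethoxy-4-methylphenyl)-4,4,5,5-tetramethyl-1,3,2-dioxaborolane
Product: 3 5-bromo-1,3-dimethoxy-2-methylbenzene
Conditions: CuBr2, MeOH/H2O, 80 °C
Reagents that add atoms: copper dibromide CuBr2, Br[Cu]Br
Why: Copper-mediated bromodeboronation of an aryl boronic ester is an ipso substitution, so the meta position fixed in step 1 is kept; methyl ethers tolerate the acidic aqueous methanol.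

**Step 3**
Reactants: 3 5-bromo-1,3-dimethoxy-2-methylbenzene
Product: 5 1-bromo-3,5-dimethoxy-2,4-dimethylbenzene, via aryllithium 4 (not isolated)
Conditions: LiN(i-Pr)2 (1.05 equiv), THF, −78 °C; MeI, −78 °C → rt
Reagents that add atoms: iodomethane, CI
Why: Directed ortho-lithiation: the two equivalent ring hydrogens of 3 lie between bromine and methoxy and are the most acidic, the amide base cannot exchange the bromine, and at −78 °C aryllithium 4 should not lose LiBr before iodomethane alkylates it.

**Step 4**
Reactants: 6 ethyl (S)-lactate
Product: 7 ethyl (2S)-2-[(tert-butyldimethylsilyl)oxy]propanoate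
Conditions: TBSCl, imidazole, DMF, rt
Reagents that add atoms: tert-butyl(chloro)dimethylsilane, CC(C)(C)[Si](C)(C)Cl
Why: Standard imidazole-promoted silylation of a secondary alcohol; the stereocentre is not involved.

**Step 5**
Reactants: 7 ethyl (2S)-2-[(tert-butyldimethylsilyl)oxy]propanoate
Product: 8 (2S)-2-[(tert-butyldimethylsilyl)oxy]-N-methoxy-N-methylpropanamide
Conditions: MeNH(OMe)·HCl, i-PrMgCl, THF, −20 °C → 0 °C
Reagents that add atoms: N,O-dimethylhydroxylamine hydrochloride, CNOC.Cl
Why: Weinreb amide formation by aminolysis of the ester with the chloromagnesium amide made in the flask; at low temperature this weakly basic amide attacks the carbonyl faster than it removes the α-hydrogen, so the (S) centre is kept.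

**Step 6**
Reactants: 5 1-bromo-3,5-dimethoxy-2,4-dimethylbenzene; 8 (2S)-2-[(tert-butyldimethylsilyl)oxy]-N-methoxy-N-methylpropanamide
Product: 10 (2S)-2-[(tert-butyldimethylsilyl)oxy]-1-(3,5-dimethoxy-2,4-dimethylphenyl)propan-1-one, via arylmagnesium bromide 9 (not isolated)
Conditions: Mg turnings, THF, 50 °C; then 8, 0 °C → rt; 1 M HCl, 0 °C
Reagents that add atoms: none
Why: Weinreb ketone synthesis: magnesium insertion gives 9, which adds only once because the magnesium chelate of the tetrahedral adduct survives until the acid quench; the ketone never meets the basic Grignard reagent, so its α-centre is not enolised.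

**Step 7**
Reactants: 10 (2S)-2-[(tert-butyldimethylsilyl)oxy]-1-(3,5-dimethoxy-2,4-dimethylphenyl)propan-1-one
Product: 11 tert-butyl{[(2S)-3-(3,5-dimethoxy-2,4-dimethylphenyl)but-3-en-2-yl]oxy}dimethylsilane
Conditions: Cp2TiMe2, toluene/THF, 65 °C, dark
Reagents that add atoms: dimethyltitanocene Cp2TiMe2, C[Ti+2]C.c1cc[cH-]c1.c1cc[cH-]c1
Why: Petasis methylenation: loss of methane gives the titanocene methylidene, which turns C=O into C=CH2 by [2+2] cycloaddition and cycloreversion; the reagent is not basic, so the hindered, enolisable α-silyloxy aryl ketone should be methylenated without loss of configuration, which a phosphorus ylide would put at risk.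

**Step 8**
Reactants: 11 tert-butyl{[(2S)-3-(3,5-dimethoxy-2,4-dimethylphenyl)but-3-en-2-yl]oxy}dimethylsilane
Product: 12 (2S)-3-(3,5-dimethoxy-2,4-dimethylphenyl)but-3-en-2-ol
Conditions: Bu4NF, THF, 0 °C → rt
Reagents that add atoms: none
Why: Fluoride-induced desilylation frees the allylic hydroxyl that the key step needs as its directing group; nothing else in 11 reacts with fluoride.

**Step 9**
Reactants: 12 (2S)-3-(3,5-dimethoxy-2,4-dimethylphenyl)but-3-en-2-ol
Product: 13 (2S,3R)-3-(3,5-dimethoxy-2,4-dimethylphenyl)butan-2-ol
Conditions: H2 (60 bar), [Rh(nbd)(dppb)]BF4 (5 mol %; nbd = norbornadiene, dppb = 1,4-bis(diphenylphosphino)butane), CH2Cl2, 25 °C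
Reagents that add atoms: none
Why: This is a hydroxyl-directed homogeneous hydrogenation, the known anti-selective reduction of 2-substituted allylic alcohols by cationic rhodium diphosphine catalysts. Hydrogen first removes norbornadiene from monovalent rhodium, and the hydroxyl and the C=C bond of 12 then occupy the two free sites of the [Rh(dppb)]+ fragment. Oxidative addition of H2 gives a trivalent rhodium dihydride, and migratory insertion followed by reductive elimination delivers both hydrogens to the alkene face held next to the metal. No ring is closed and no skeletal bond is formed; the one new stereocentre is the benzylic carbon. It is controlled by the (S) carbinol: in the chelate the C–O bond stands roughly perpendicular to the alkene plane, and 1,2-allylic strain between the carbinol methyl group and the aryl ring places the carbinol hydrogen, not the methyl group, next to the aryl ring. Only one alkene face can then reach rhodium, and the new benzylic C–H bond forms on it, which gives the (2S,3R) anti isomer. The step needs facial selectivity and must outrun isomerisation of the allylic alcohol to the saturated ketone through a rhodium hydride. The free hydroxyl, the unhindered =CH2 terminus and the ortho methyl group (which turns the aryl ring out of the alkene plane, so chelation is the only directing element) secure the first, and the high hydrogen pressure secures the second.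

**Step 10**
Reactants: 13 (2S,3R)-3-(3,5-dimethoxy-2,4-dimethylphenyl)butan-2-ol
Product: 14 5-[(2R,3S)-3-hydroxybutan-2-yl]-2,4-dimethylbenzene-1,3-diol
Conditions: BBr3, CH2Cl2, −78 °C → 0 °C; aq. NaHCO3
Reagents that add atoms: none
Why: Boron tribromide cleavage of aryl methyl ethers (O–B complexation, then SN2 attack of bromide on the methyl group) frees both phenols at once; the carbinol is held as a borate and should not ionise, because the ring oxygens are meta to the ipso carbon and, being complexed, cannot support an aryl-bridged cation.

**Step 11**
Reactants: 14 5-[(2R,3S)-3-hydroxybutan-2-yl]-2,4-dimethylbenzene-1,3-diol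
Product: 16 5-[(2R,3S)-3-[(tert-butyldimethylsilyl)oxy]butan-2-yl]-2,4-dimethylbenzene-1,3-diol, via tris-silyl ether 15 (not isolated)
Conditions: TBSOTf, 2,6-lutidine, CH2Cl2, 0 °C → rt; then K2CO3, MeOH, rt, under argon
Reagents that add atoms: tert-butyldimethylsilyl triflate, CC(C)(C)[Si](C)(C)OS(=O)(=O)C(F)(F)F
Why: Exhaustive silylation gives 15, and carbonate in methanol then cleaves only the aryl silyl ethers, because a phenoxide leaves silicon far more readily than a hindered secondary alkoxide; the carbinol is thus masked before any aldehyde exists.

**Step 12**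
Reactants: 16 5-[(2R,3S)-3-[(tert-butyldimethylsilyl)oxy]butan-2-yl]-2,4-dimethylbenzene-1,3-diol
Product: 18 2-[(2R,3S)-3-[(tert-butyldimethylsilyl)oxy]butan-2-yl]-4,6-dihydroxy-3,5-dimethylbenzaldehyde, via benzylic alcohol 17 (not isolated)
Conditions: MgCl2, Et3N, (CH2O)n, THF, 65 °C; 1 M HCl, 0 °C
Reagents that add atoms: paraformaldehyde (as formaldehyde), C=O
Why: Magnesium-mediated ortho-formylation of phenols (Casnati–Skattebøl reaction): the magnesium phenoxide delivers formaldehyde to its ortho carbon, the only unsubstituted ring position, and benzylic alcohol 17 is oxidised in the flask by hydride transfer to a second formaldehyde; the basic medium leaves the alkyl silyl ether alone.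

**Step 13**
Reactants: 19 methyl (R)-3-hydroxybutanoate
Product: 20 methyl (3R)-3-[(tert-butyldimethylsilyl)oxy]butanoate
Conditions: TBSCl, imidazole, DMF, rt
Reagents that add atoms: tert-butyl(chloro)dimethylsilane, CC(C)(C)[Si](C)(C)Cl
Why: Standard silylation; the masked hydroxyl cannot quench the carbanion of step 15 or start a retro-aldol cleavage.

**Step 14**
Reactants: 20 methyl (3R)-3-[(tert-butyldimethylsilyl)oxy]butanoate
Product: 21 (3R)-3-[(tert-butyldimethylsilyl)oxy]-N-methoxy-N-methylbutanamide
Conditions: MeNH(OMe)·HCl, i-PrMgCl, THF, −20 °C → 0 °C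
Reagents that add atoms: N,O-dimethylhydroxylamine hydrochloride, CNOC.Cl
Why: Weinreb amide formation as in step 5; at low temperature the magnesium amide should not eliminate the β-silyloxy group.

**Step 15**
Reactants: 21 (3R)-3-[(tert-butyldimethylsilyl)oxy]-N-methoxy-N-methylbutanamide; 22 ethyl acetoacetate
Product: 24 ethyl (7R)-7-[(tert-butyldimethylsilyl)oxy]-3,5-dioxooctanoate, via acetoacetate dianion 23 (not isolated)
Conditions: 22 (2.2 equiv), NaH, THF, 0 °C; n-BuLi, 0 °C; then 21, −78 °C → 0 °C; aq. HCl to pH 4
Reagents that add atoms: none
Why: Acylation of the acetoacetate dianion (Weiler dianion): the more basic terminal carbon of 23 attacks the Weinreb amide, whose chelated tetrahedral adduct stops the reaction at the ketone stage until acidification; the stereocentre is not α to any carbonyl and is untouched.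

**Step 16**
Reactants: 24 ethyl (7R)-7-[(tert-butyldimethylsilyl)oxy]-3,5-dioxooctanoate
Product: 26 ethyl 2-[(2R)-2-methyl-4-oxo-3,4-dihydro-2H-pyran-6-yl]acetate, via hydroxy diketo ester 25 (not isolated)
Conditions: CF3CO2H/H2O (9:1), CH2Cl2, 0 °C → rt
Reagents that add atoms: none
Why: Acid removes the silyl group, and the hydroxyl of 25 adds to the C3 ketone, the only carbonyl it can reach through a six-membered ring (6-exo-trig hemiketal formation); loss of water gives the vinylogous ester, and the C–O bond at the stereocentre is never broken.

**Step 17**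
Reactants: 18 2-[(2R,3S)-3-[(tert-butyldimethylsilyl)oxy]butan-2-yl]-4,6-dihydroxy-3,5-dimethylbenzaldehyde; 26 ethyl 2-[(2R)-2-methyl-4-oxo-3,4-dihydro-2H-pyran-6-yl]acetate
Product: 28 5-[(2R,3S)-3-[(tert-butyldimethylsilyl)oxy]butan-2-yl]-7-hydroxy-6,8-dimethyl-3-[(2R)-2-methyl-4-oxo-3,4-dihydro-2H-pyran-6-yl]-2H-chromen-2-one, via arylidene ester 27 (not isolated)
Conditions: piperidine (0.2 equiv), AcOH (0.2 equiv), EtOH, 50 °C
Reagents that add atoms: none
Why: Knoevenagel condensation followed by lactonisation, the standard coumarin synthesis from salicylaldehydes: the amine activates the aldehyde as an iminium ion, the only acidic methylene of 26 condenses to 27, and the ortho phenol then displaces ethanol to close ring B; the buffered catalyst is chosen so that the β-alkoxy ketone of ring C is not opened.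

**Step 18**
Reactants: 28 5-[(2R,3S)-3-[(tert-butyldimethylsilyl)oxy]butan-2-yl]-7-hydroxy-6,8-dimethyl-3-[(2R)-2-methyl-4-oxo-3,4-dihydro-2H-pyran-6-yl]-2H-chromen-2-one
Product: 29 7-hydroxy-5-[(2R,3S)-3-hydroxybutan-2-yl]-6,8-dimethyl-3-[(2R)-2-methyl-4-oxo-3,4-dihydro-2H-pyran-6-yl]-2H-chromen-2-one
Conditions: HF·pyridine, pyridine/THF, 0 °C → rt
Reagents that add atoms: none
Why: Desilylation through Si–F bond formation under weakly acidic conditions, which should spare the base-labile ring C, the lactone and all three stereocentres.

## Compound list

1 | 2,6-dimethoxytoluene | Cc1c(OC)cccc1OC | starting material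
2 | 2-(3,5-dimethoxy-4-methylphenyl)-4,4,5,5-tetramethyl-1,3,2-dioxaborolane | Cc1c(OC)cc(cc1OC)B1OC(C)(C)C(C)(C)O1 | intermediate
3 | 5-bromo-1,3-dimethoxy-2-methylbenzene | Cc1c(OC)cc(Br)cc1OC | intermediate
4 | (6-bromo-2,4-dimethoxy-3-methylphenyl)lithium | [Li]c1c(Br)cc(OC)c(C)c1OC | intermediate
5 | 1-bromo-3,5-dimethoxy-2,4-dimethylbenzene | Cc1c(Br)cc(OC)c(C)c1OC | intermediate
6 | ethyl (S)-lactate | CCOC(=O)[C@H](C)O | starting material
7 | ethyl (2S)-2-[(tert-butyldimethylsilyl)oxy]propanoate | CCOC(=O)[C@H](C)O[Si](C)(C)C(C)(C)C | intermediate
8 | (2S)-2-[(tert-butyldimethylsilyl)oxy]-N-methoxy-N-methylpropanamide | CON(C)C(=O)[C@H](C)O[Si](C)(C)C(C)(C)C | intermediate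
9 | bromo(3,5-dimethoxy-2,4-dimethylphenyl)magnesium | Cc1c([Mg]Br)cc(OC)c(C)c1OC | intermediate
10 | (2S)-2-[(tert-butyldimethylsilyl)oxy]-1-(3,5-dimethoxy-2,4-dimethylphenyl)propan-1-one | COc1cc(C(=O)[C@H](C)O[Si](C)(C)C(C)(C)C)c(C)c(OC)c1C | intermediate
11 | tert-butyl{[(2S)-3-(3,5-dimethoxy-2,4-dimethylphenyl)but-3-en-2-yl]oxy}dimethylsilane | C=C(c1cc(OC)c(C)c(OC)c1C)[C@H](C)O[Si](C)(C)C(C)(C)C | intermediate
12 | (2S)-3-(3,5-dimethoxy-2,4-dimethylphenyl)but-3-en-2-ol | C=C(c1cc(OC)c(C)c(OC)c1C)[C@H](C)O | intermediate
13 | (2S,3R)-3-(3,5-dimethoxy-2,4-dimethylphenyl)butan-2-ol | COc1cc([C@@H](C)[C@H](C)O)c(C)c(OC)c1C | intermediate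
14 | 5-[(2R,3S)-3-hydroxybutan-2-yl]-2,4-dimethylbenzene-1,3-diol | Oc1cc([C@@H](C)[C@H](C)O)c(C)c(O)c1C | intermediate
15 | tert-butyl{[(2S,3R)-3-{3,5-bis[(tert-butyldimethylsilyl)oxy]-2,4-dimethylphenyl}butan-2-yl]oxy}dimethylsilane | CC(C)(C)[Si](C)(C)Oc1cc([C@@H](C)[C@H](C)O[Si](C)(C)C(C)(C)C)c(C)c(O[Si](C)(C)C(C)(C)C)c1C | intermediate
16 | 5-[(2R,3S)-3-[(tert-butyldimethylsilyl)oxy]butan-2-yl]-2,4-dimethylbenzene-1,3-diol | Oc1cc([C@@H](C)[C@H](C)O[Si](C)(C)C(C)(C)C)c(C)c(O)c1C | intermediate
17 | 5-[(2R,3S)-3-[(tert-butyldimethylsilyl)oxy]butan-2-yl]-4-(hydroxymethyl)-2,6-dimethylbenzene-1,3-diol | Oc1c(CO)c([C@@H](C)[C@H](C)O[Si](C)(C)C(C)(C)C)c(C)c(O)c1C | intermediate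
18 | 2-[(2R,3S)-3-[(tert-butyldimethylsilyl)oxy]butan-2-yl]-4,6-dihydroxy-3,5-dimethylbenzaldehyde | Oc1c(C=O)c([C@@H](C)[C@H](C)O[Si](C)(C)C(C)(C)C)c(C)c(O)c1C | intermediate
19 | methyl (R)-3-hydroxybutanoate | COC(=O)C[C@@H](C)O | starting material
20 | methyl (3R)-3-[(tert-butyldimethylsilyl)oxy]butanoate | COC(=O)C[C@@H](C)O[Si](C)(C)C(C)(C)C | intermediate
21 | (3R)-3-[(tert-butyldimethylsilyl)oxy]-N-methoxy-N-methylbutanamide | CON(C)C(=O)C[C@@H](C)O[Si](C)(C)C(C)(C)C | intermediate
22 | ethyl acetoacetate | CCOC(=O)CC(C)=O | starting material
23 | sodium lithium dianion of ethyl acetoacetate | [Na+].[Li+].CCOC(=O)[CH-]C(=O)[CH2-] | intermediate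
24 | ethyl (7R)-7-[(tert-butyldimethylsilyl)oxy]-3,5-dioxooctanoate | CCOC(=O)CC(=O)CC(=O)C[C@@H](C)O[Si](C)(C)C(C)(C)C | intermediate
25 | ethyl (7R)-7-hydroxy-3,5-dioxooctanoate | CCOC(=O)CC(=O)CC(=O)C[C@@H](C)O | intermediate
26 | ethyl 2-[(2R)-2-methyl-4-oxo-3,4-dihydro-2H-pyran-6-yl]acetate | CCOC(=O)CC1=CC(=O)C[C@@H](C)O1 | intermediate
27 | ethyl 3-{2-[(2R,3S)-3-[(tert-butyldimethylsilyl)oxy]butan-2-yl]-4,6-dihydroxy-3,5-dimethylphenyl}-2-[(2R)-2-methyl-4-oxo-3,4-dihydro-2H-pyran-6-yl]prop-2-enoate (alkene geometry not fixed) | CCOC(=O)C(=Cc1c(O)c(C)c(O)c(C)c1[C@@H](C)[C@H](C)O[Si](C)(C)C(C)(C)C)C1=CC(=O)C[C@@H](C)O1 | intermediate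
28 | 5-[(2R,3S)-3-[(tert-butyldimethylsilyl)oxy]butan-2-yl]-7-hydroxy-6,8-dimethyl-3-[(2R)-2-methyl-4-oxo-3,4-dihydro-2H-pyran-6-yl]-2H-chromen-2-one | Cc1c(O)c(C)c2oc(=O)c(C3=CC(=O)C[C@@H](C)O3)cc2c1[C@@H](C)[C@H](C)O[Si](C)(C)C(C)(C)C | intermediate
29 | 7-hydroxy-5-[(2R,3S)-3-hydroxybutan-2-yl]-6,8-dimethyl-3-[(2R)-2-methyl-4-oxo-3,4-dihydro-2H-pyran-6-yl]-2H-chromen-2-one | Cc1c(O)c(C)c2oc(=O)c(C3=CC(=O)C[C@@H](C)O3)cc2c1[C@@H](C)[C@H](C)O | target

## Step count and least certain steps

Total step count: 18. Longest linear sequence: 12 steps (1, 2, 3, 6, 7, 8, 9, 10, 11, 12, 17, 18 from compound 1). The lactate branch (steps 4 and 5) and the ring-C branch (steps 13 to 16) are side arms.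

**Step 9 (key step).** The catalyst may isomerise the allylic alcohol to the saturated ketone through a rhodium hydride, which would destroy both stereocentres. Facial control may be incomplete if hydroxyl chelation is weakened, for example by η6 binding of the electron-rich arene to the cationic metal or by traces of ammonium salts carried over from step 8; the same binding may slow turnover. Fallback: the route leaves from bromide 5 as its Grignard reagent 9. CuI-catalysed opening of commercial (2R,3R)-2,3-dimethyloxirane (C[C@H]1O[C@@H]1C), with inversion at the attacked carbon, should give (2R,3R)-3-(3,5-dimethoxy-2,4-dimethylphenyl)butan-2-ol F1. Mitsunobu inversion of the carbinol with 4-nitrobenzoic acid, PPh3 and diisopropyl azodicarboxylate should give (2S,3R)-3-(3,5-dimethoxy-2,4-dimethylphenyl)butan-2-yl 4-nitrobenzoate F2. Methanolysis with K2CO3 in MeOH returns to the route at 13. Both stereocentres then come from the epoxide and no hydrogenation is needed.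

**Step 12.** The benzylic alcohol 17 may condense with a second arene through a quinone methide instead of being oxidised, or conversion may stall at the crowded position. Fallback: the route leaves from 16. Benzylation (BnBr, K2CO3, DMF) gives tert-butyl{[(2S,3R)-3-[3,5-bis(benzyloxy)-2,4-dimethylphenyl]butan-2-yl]oxy}dimethylsilane F3. Ring bromination with N-bromosuccinimide in MeCN at 0 °C gives {[(2S,3R)-3-[3,5-bis(benzyloxy)-2-bromo-4,6-dimethylphenyl]butan-2-yl]oxy}(tert-butyl)dimethylsilane F4. Bromine–lithium exchange with t-BuLi in THF at −78 °C and quenching with DMF gives 4,6-bis(benzyloxy)-2-[(2R,3S)-3-[(tert-butyldimethylsilyl)oxy]butan-2-yl]-3,5-dimethylbenzaldehyde F5. Hydrogenolysis over Pd on carbon (Pd/C) in ethyl acetate, stopped after two equivalents of hydrogen, returns to the route at 18.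

**Step 17.** Condensation may be slow at the doubly ortho-substituted aldehyde, which is further deactivated as a phenoxide. The amine may add at C6' or promote β-elimination in ring C, with loss of configuration at C2'. Reaction through C5' instead of the methylene is also possible. Fallback: the route leaves from 18. Knoevenagel condensation and lactonisation with ethyl acetoacetate 22 (piperidine, EtOH) gives 3-acetyl-5-[(2R,3S)-3-[(tert-butyldimethylsilyl)oxy]butan-2-yl]-7-hydroxy-6,8-dimethyl-2H-chromen-2-one F6. Its lithium enolate (LiN(SiMe3)2, 3 equiv, THF, −78 °C) is acylated by Weinreb amide 21 to give 5-[(2R,3S)-3-[(tert-butyldimethylsilyl)oxy]butan-2-yl]-3-[(5R)-5-[(tert-butyldimethylsilyl)oxy]-3-oxohexanoyl]-7-hydroxy-6,8-dimethyl-2H-chromen-2-one F7. Aqueous HF in MeCN then removes both silyl groups and closes ring C by hemiketal formation and dehydration, which returns to the route at the target 29. Ring C is then formed last and never meets an amine.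

**Step 10.** The borate of the carbinol may be converted into a secondary bromide, or the aryl group may migrate through a bridged cation, with loss of the hydroxyl or of configuration. Fallback: the route leaves from 13. Acetylation (Ac2O, 4-dimethylaminopyridine, pyridine) gives (2S,3R)-3-(3,5-dimethoxy-2,4-dimethylphenyl)butan-2-yl acetate F8. BBr3 at −78 °C → −20 °C gives (2S,3R)-3-(3,5-dihydroxy-2,4-dimethylphenyl)butan-2-yl acetate F9, in which the ester oxygen cannot form a borate leaving group. K2CO3 in MeOH returns to the route at 14.

**Step 3.** Proton transfer between aryllithium 4 and product 5 during the quench may cause over-methylation at the second position between bromine and methoxy, with return of 3. Loss of LiBr from 4 to an aryne is possible if the temperature rises. Fallback: the route leaves from 3. The same lithiation is quenched with DMF to give 6-bromo-2,4-dimethoxy-3-methylbenzaldehyde F10, whose aminoalkoxide precursor cannot be deprotonated again. Ionic hydrogenation of the electron-rich aldehyde (Et3SiH, CF3CO2H) reduces the formyl group to methyl and returns to the route at 5.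

## Further compounds

F1 | step 9 | (2R,3R)-3-(3,5-dimethoxy-2,4-dimethylphenyl)butan-2-ol | COc1cc([C@@H](C)[C@@H](C)O)c(C)c(OC)c1C
F2 | step 9 | (2S,3R)-3-(3,5-dimethoxy-2,4-dimethylphenyl)butan-2-yl 4-nitrobenzoate | COc1cc([C@@H](C)[C@H](C)OC(=O)c2ccc(cc2)[N+](=O)[O-])c(C)c(OC)c1C
F3 | step 12 | tert-butyl{[(2S,3R)-3-[3,5-bis(benzyloxy)-2,4-dimethylphenyl]butan-2-yl]oxy}dimethylsilane | C(c1ccccc1)Oc1cc([C@@H](C)[C@H](C)O[Si](C)(C)C(C)(C)C)c(C)c(OCc2ccccc2)c1C
F4 | step 12 | {[(2S,3R)-3-[3,5-bis(benzyloxy)-2-bromo-4,6-dimethylphenyl]butan-2-yl]oxy}(tert-butyl)dimethylsilane | C(c1ccccc1)Oc1c(Br)c([C@@H](C)[C@H](C)O[Si](C)(C)C(C)(C)C)c(C)c(OCc2ccccc2)c1C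
F5 | step 12 | 4,6-bis(benzyloxy)-2-[(2R,3S)-3-[(tert-butyldimethylsilyl)oxy]butan-2-yl]-3,5-dimethylbenzaldehyde | C(c1ccccc1)Oc1c(C=O)c([C@@H](C)[C@H](C)O[Si](C)(C)C(C)(C)C)c(C)c(OCc2ccccc2)c1C
F6 | step 17 | 3-acetyl-5-[(2R,3S)-3-[(tert-butyldimethylsilyl)oxy]butan-2-yl]-7-hydroxy-6,8-dimethyl-2H-chromen-2-one | CC(=O)c1cc2c([C@@H](C)[C@H](C)O[Si](C)(C)C(C)(C)C)c(C)c(O)c(C)c2oc1=O
F7 | step 17 | 5-[(2R,3S)-3-[(tert-butyldimethylsilyl)oxy]butan-2-yl]-3-[(5R)-5-[(tert-butyldimethylsilyl)oxy]-3-oxohexanoyl]-7-hydroxy-6,8-dimethyl-2H-chromen-2-one | C[C@@H](O[Si](C)(C)C(C)(C)C)CC(=O)CC(=O)c1cc2c([C@@H](C)[C@H](C)O[Si](C)(C)C(C)(C)C)c(C)c(O)c(C)c2oc1=O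
F8 | step 10 | (2S,3R)-3-(3,5-dimethoxy-2,4-dimethylphenyl)butan-2-yl acetate | COc1cc([C@@H](C)[C@H](C)OC(C)=O)c(C)c(OC)c1C
F9 | step 10 | (2S,3R)-3-(3,5-dihydroxy-2,4-dimethylphenyl)butan-2-yl acetate | Oc1cc([C@@H](C)[C@H](C)OC(C)=O)c(C)c(O)c1C
F10 | step 3 | 6-bromo-2,4-dimethoxy-3-methylbenzaldehyde | COc1cc(Br)c(C=O)c(OC)c1C
A1 | alternative 1 | 7-hydroxy-2,2,6,8-tetramethyl-5-[(2R,3S)-3-(tert-butyldimethylsilyloxy)butan-2-yl]-4H-1,3-benzodioxin-4-one | CC1(C)OC(=O)c2c(O1)c(C)c(O)c(C)c2[C@@H](C)[C@H](C)O[Si](C)(C)C(C)(C)C
A2 | alternative 2 | 5-[(2R,3S)-3-(tert-butyldimethylsilyloxy)butan-2-yl]-7-(tert-butyldimethylsilyloxy)-3-{5-[(2R)-2-hydroxypropyl]-1,2-oxazol-3-yl}-6,8-dimethyl-2H-chromen-2-one | C(c1cc(-c2cc3c([C@@H](C)[C@H](C)O[Si](C)(C)C(C)(C)C)c(C)c(O[Si](C)(C)C(C)(C)C)c(C)c3oc2=O)no1)[C@@H](C)O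
A3 | alternative 2 | (R)-pent-4-yn-2-ol | C#CC[C@@H](C)O
A4 | alternative 2 | 5-[(2R,3S)-3-(tert-butyldimethylsilyloxy)butan-2-yl]-7-(tert-butyldimethylsilyloxy)-6,8-dimethyl-2-oxo-2H-chromene-3-carbonitrile oxide | [O-][N+]#Cc1cc2c([C@@H](C)[C@H](C)O[Si](C)(C)C(C)(C)C)c(C)c(O[Si](C)(C)C(C)(C)C)c(C)c2oc1=O
A5 | alternative 3 | 5-[(2R,3S)-3-(tert-butyldimethylsilyloxy)butan-2-yl]-7-(methoxymethoxy)-6,8-dimethyl-3-[(2R)-2-methyl-4-oxo-3,4-dihydro-2H-pyran-6-yl]-2H-chromen-2-one | Cc1c(OCOC)c(C)c2oc(=O)c(C3=CC(=O)C[C@@H](C)O3)cc2c1[C@@H](C)[C@H](C)O[Si](C)(C)C(C)(C)C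
A6 | alternative 3 | (2E)-3-{2-[(2R,3S)-3-(tert-butyldimethylsilyloxy)butan-2-yl]-4-(methoxymethoxy)-3,5-dimethylphenyl}-2-[(2R)-2-methyl-4-oxo-3,4-dihydro-2H-pyran-6-yl]prop-2-enoic acid | OC(=O)/C(=C/c1cc(C)c(OCOC)c(C)c1[C@@H](C)[C@H](C)O[Si](C)(C)C(C)(C)C)C1=CC(=O)C[C@@H](C)O1
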